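**Plan**
- Retrosynthesis: the propionyl C=O, ring C2 and the C3 enol carbon form one 1,3-dicarbonyl unit, which is folded back into a 3-ethylisoxazole (released at the end by N–O reduction and hydrolysis). The carbocycle is then cut at C4–C5 and at C6–C1.
- These cuts give a laterally lithiated ethyl 5-alkylisoxazole-4-carboxylate (C1–C4 plus the mask) and bis(prenyl)ketene (C5, C6 and the geminal prenyl pair).
- Forward: the isoxazole ring is made first (enamine plus nitrile oxide) and its 5-methyl is prenylated. The ketene comes from diethyl malonate in five steps. One annulation closes the six-membered carbocycle, and the isoxazole is opened last.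
- Stereochemistry: the target has no stereocentre (C6 carries two identical prenyl groups and every alkene ends in CMe2), so none has to be set. Racemic centres in transient intermediates disappear.

Key step: step 9

Remark on the chemistry: the target, 17 and 18 are each drawn as one tautomer of a mobile enol system. Ring positions C1–C6 follow the cyclohexadienone numbering of the target (C1 ring carbonyl, C2 propionyl, C3 and C5 enol carbons, C4 monoprenyl, C6 diprenyl).

**Route**

Step 1
Reactants: 1 ethyl acetoacetate
Product: 2 ethyl (E)-3-(pyrrolidin-1-yl)but-2-enoate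
Conditions: pyrrolidine (1.05 equiv), toluene, reflux, Dean–Stark trap
Reagents that add atoms: pyrrolidine, C1CCNC1
Why: Enamine condensation of the ketone carbonyl of a β-keto ester with a secondary amine, driven by azeotropic removal of water, should give the conjugated E enamino ester.

Step 2
Reactants: 2 ethyl (E)-3-(pyrrolidin-1-yl)but-2-enoate; 3 1-nitropropane
Product: 6 ethyl 3-ethyl-5-methyl-1,2-oxazole-4-carboxylate, via propanenitrile oxide 4 (not isolated), via pyrrolidinyl isoxazoline cycloadduct 5 (not isolated)
Conditions: POCl3, Et3N, CHCl3, 0 °C → rt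
Reagents that add atoms: none
Why: POCl3/Et3N dehydrates the primary nitroalkane to nitrile oxide 4, whose Huisgen 1,3-dipolar cycloaddition to the electron-rich enamine places oxygen on the amine-bearing carbon, and loss of pyrrolidine from 5 aromatises the ring to a single regioisomer.

Step 3
Reactants: 6 ethyl 3-ethyl-5-methyl-1,2-oxazole-4-carboxylate; 7 1-bromo-3-methylbut-2-ene (prenyl bromide)
Product: 8 ethyl 3-ethyl-5-(4-methylpent-3-en-1-yl)-1,2-oxazole-4-carboxylate
Conditions: LiN(iPr)2 (1.05 equiv), THF, −78 °C; then 7 (1.1 equiv), −78 → −30 °C
Reagents that add atoms: none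
Why: Lateral metalation followed by alkylation should work because the C5 methyl is the most acidic C–H (its anion is delocalised through C4=C5 into the ester, unlike the 3-ethyl CH2) and the primary allylic bromide reacts by SN2 at low temperature.

Step 4
Reactants: 9 diethyl malonate; 7 1-bromo-3-methylbut-2-ene
Product: 11 diethyl 2,2-bis(3-methylbut-2-en-1-yl)propanedioate, via diethyl 2-(3-methylbut-2-en-1-yl)propanedioate 10 (not isolated)
Conditions: NaH (2.3 equiv), 7 (2.2 equiv), THF, 0 → 60 °C
Reagents that add atoms: none
Why: In this malonic ester alkylation two successive SN2 reactions of the sodium malonate with the reactive allylic bromide should place both prenyl groups on one carbon, the mono-alkylated ester 10 being deprotonated again in the same flask.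

Step 5
Reactants: 11 diethyl 2,2-bis(3-methylbut-2-en-1-yl)propanedioate
Product: 12 2,2-bis(3-methylbut-2-en-1-yl)propanedioic acid
Conditions: KOH (6 equiv), EtOH/H2O, reflux; then cold 1 M HCl to pH 2
Reagents that add atoms: water, O
Why: Saponification of both esters by hydroxide, followed by brief acidification in the cold, should give the diacid without acid-induced addition of a carboxyl group to a prenyl alkene.

Step 6
Reactants: 12 2,2-bis(3-methylbut-2-en-1-yl)propanedioic acid
Product: 13 5-methyl-2-(3-methylbut-2-en-1-yl)hex-4-enoic acid
Conditions: neat, 150 °C, argon, until gas evolution stops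
Reagents that add atoms: none
Why: Thermal decarboxylation of a geminal diacid through the cyclic six-membered transition state, the last stage of the malonic ester synthesis, should leave the disubstituted acetic acid with both alkenes intact.

Step 7
Reactants: 13 5-methyl-2-(3-methylbut-2-en-1-yl)hex-4-enoic acid
Product: 14 5-methyl-2-(3-methylbut-2-en-1-yl)hex-4-enoyl chloride
Conditions: (COCl)2 (1.2 equiv), DMF (cat.), CH2Cl2, 0 °C → rt; volatiles removed in vacuo
Reagents that add atoms: oxalyl chloride, O=C(Cl)C(=O)Cl
Why: Vilsmeier-type activation by oxalyl chloride/DMF forms the acid chloride in the cold while HCl escapes, so the trisubstituted alkenes should not be hydrochlorinated.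

Step 8
Reactants: 14 5-methyl-2-(3-methylbut-2-en-1-yl)hex-4-enoyl chloride
Product: 15 bis(3-methylbut-2-en-1-yl)ketene (5-methyl-2-(3-methylbut-2-en-1-yl)hexa-1,4-dien-1-one)
Conditions: Et3N (1.5 equiv), Et2O, rt → reflux; filtration under argon; bulb-to-bulb distillation; used at once as a THF solution
Reagents that add atoms: none
Why: Dehydrochlorination of an α,α-dialkyl acyl chloride by a tertiary amine is the standard route to dialkylketenes, which dimerise slowly enough to be freed from the ammonium salt and distilled.

Step 9
Reactants: 8 ethyl 3-ethyl-5-(4-methylpent-3-en-1-yl)-1,2-oxazole-4-carboxylate; 15 bis(3-methylbut-2-en-1-yl)ketene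
Product: 17 3-ethyl-6-hydroxy-5,5,7-tris(3-methylbut-2-en-1-yl)-1,2-benzoxazol-4(5H)-one, via lithium enolate of the ketene adduct 16 (not isolated)
Conditions: LiN(iPr)2 (1.05 equiv), THF, −78 °C; 15 (1.0 equiv) added slowly, −78 °C; then → 0 °C; cold 1 M HCl
Reagents that add atoms: none
Why: Proposed new method: LiN(iPr)2 removes a proton from the CH2 on isoxazole C5 (a vinylogous ester enolate), this carbanion adds to the central carbon of ketene 15 and so gives only the lithium enolate 16 whose carbon terminus bears both prenyl groups (C4–C5 bond), and 16 then acylates itself on the neighbouring ethyl ester, expelling ethoxide and creating the quaternary carbon (C6–C1 bond). The closest known reactions are the Michael–Claisen annulation of lateral toluate-type carbanions, the lateral metalation of 5-alkylisoxazole-4-carboxylates and the addition of organolithiums to ketenes to give regiodefined enolates, the ketene here taking the place of the Michael acceptor. The one ring formed, the six-membered carbocycle, closes in a 6-(enolendo)-exo-trig Claisen (Dieckmann-type) mode onto an ester held ortho on the rigid heteroarene. No stereocentre arises, because the new quaternary carbon carries two identical prenyl groups and the racemic CH of 16 becomes sp2 in 17. The step needs C-acylation to outrun proton transfer from the doubly activated C–H of 16, O-acylation and a second ketene addition: slow addition of one equivalent of 15 at −78 °C keeps free ketene and proton donors scarce, O-acylation by an ester is reversible under the ethoxide released, and the C-acylated product is drained as the stabilised enolate of the vinylogous acid 17. The isoxazole is what leaves the ester neutral and electrophilic, since the unmasked triketone array would sit as an unreactive enolate under these conditions.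

Step 10
Reactants: 17 3-ethyl-6-hydroxy-5,5,7-tris(3-methylbut-2-en-1-yl)-1,2-benzoxazol-4(5H)-one
Product: 18 2-(1-aminopropylidene)-5-hydroxy-4,6,6-tris(3-methylbut-2-en-1-yl)cyclohex-4-ene-1,3-dione
Conditions: Mo(CO)6 (1.0 equiv), MeCN/H2O, 80 °C, argon
Reagents that add atoms: none
Why: Mo(CO)6 in wet acetonitrile cleaves the weak N–O bond of isoxazoles reductively to the vinylogous amide, water supplying the hydrogens, and should leave the trisubstituted alkenes and the enol untouched where hydrogenolysis would not.

Step 11
Reactants: 18 2-(1-aminopropylidene)-5-hydroxy-4,6,6-tris(3-methylbut-2-en-1-yl)cyclohex-4-ene-1,3-dione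
Product: 19 postlupulone (3,5-dihydroxy-4,6,6-tris(3-methylbut-2-en-1-yl)-2-propanoylcyclohexa-2,4-dien-1-one)
Conditions: degassed 2 M aq NaOH, EtOH, 70 °C, argon; then cold 1 M HCl to pH 3, work-up under argon
Reagents that add atoms: water, O
Why: Hydroxide adds to the amino-bearing carbon of the vinylogous amide and ammonia is expelled (addition–elimination hydrolysis of an enamino diketone to a β-triketone, as in the isoxazole route to 2-acylcyclohexane-1,3-diones), while the product is held as its delocalised enolate and so shielded from retro-Claisen cleavage and, under argon, from autoxidation.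

**Compound list**
1 | ethyl acetoacetate | CCOC(=O)CC(C)=O | starting material
2 | ethyl (E)-3-(pyrrolidin-1-yl)but-2-enoate | CCOC(=O)/C=C(\C)N1CCCC1 | intermediate
3 | 1-nitropropane | CCC[N+](=O)[O-] | starting material
4 | propanenitrile oxide | CCC#[N+][O-] | intermediate
5 | ethyl 3-ethyl-5-methyl-5-(pyrrolidin-1-yl)-4,5-dihydro-1,2-oxazole-4-carboxylate (racemic, relative configuration not defined) | CCOC(=O)C1C(CC)=NOC1(C)N1CCCC1 | intermediate
6 | ethyl 3-ethyl-5-methyl-1,2-oxazole-4-carboxylate | CCOC(=O)c1c(CC)noc1C | intermediate
7 | 1-bromo-3-methylbut-2-ene (prenyl bromide) | CC(C)=CCBr | starting material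
8 | ethyl 3-ethyl-5-(4-methylpent-3-en-1-yl)-1,2-oxazole-4-carboxylate | CCOC(=O)c1c(CC)noc1CCC=C(C)C | intermediate
9 | diethyl malonate | CCOC(=O)CC(=O)OCC | starting material
10 | diethyl 2-(3-methylbut-2-en-1-yl)propanedioate | CCOC(=O)C(CC=C(C)C)C(=O)OCC | intermediate
11 | diethyl 2,2-bis(3-methylbut-2-en-1-yl)propanedioate | CCOC(=O)C(CC=C(C)C)(CC=C(C)C)C(=O)OCC | intermediate
12 | 2,2-bis(3-methylbut-2-en-1-yl)propanedioic acid | OC(=O)C(CC=C(C)C)(CC=C(C)C)C(=O)O | intermediate
13 | 5-methyl-2-(3-methylbut-2-en-1-yl)hex-4-enoic acid | OC(=O)C(CC=C(C)C)CC=C(C)C | intermediate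
14 | 5-methyl-2-(3-methylbut-2-en-1-yl)hex-4-enoyl chloride | ClC(=O)C(CC=C(C)C)CC=C(C)C | intermediate
15 | bis(3-methylbut-2-en-1-yl)ketene (5-methyl-2-(3-methylbut-2-en-1-yl)hexa-1,4-dien-1-one) | O=C=C(CC=C(C)C)CC=C(C)C | intermediate
16 | lithium 5-(4-ethoxycarbonyl-3-ethyl-1,2-oxazol-5-yl)-2,10-dimethyl-7-(3-methylbut-2-en-1-yl)undeca-2,6,9-trien-6-olate (ketene adduct enolate, racemic) | CCOC(=O)c1c(CC)noc1C(CC=C(C)C)C(O[Li])=C(CC=C(C)C)CC=C(C)C | intermediate
17 | 3-ethyl-6-hydroxy-5,5,7-tris(3-methylbut-2-en-1-yl)-1,2-benzoxazol-4(5H)-one | CCc1noc2c1C(=O)C(CC=C(C)C)(CC=C(C)C)C(O)=C2CC=C(C)C | intermediate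
18 | 2-(1-aminopropylidene)-5-hydroxy-4,6,6-tris(3-methylbut-2-en-1-yl)cyclohex-4-ene-1,3-dione (exocyclic C=C geometry mobile, not defined) | CCC(N)=C1C(=O)C(CC=C(C)C)=C(O)C(CC=C(C)C)(CC=C(C)C)C1=O | intermediate
19 | postlupulone, 3,5-dihydroxy-4,6,6-tris(3-methylbut-2-en-1-yl)-2-propanoylcyclohexa-2,4-dien-1-one (no stereocentre) | CCC(=O)C1=C(O)C(CC=C(C)C)=C(O)C(CC=C(C)C)(CC=C(C)C)C1=O | target

**Count**
Total: 11 steps. Longest linear sequence: 8 steps (steps 4–11, from diethyl malonate 9). The isoxazole arm (steps 1–3) joins at step 9.

**Steps most likely to fail**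

Step 9. Proton transfer to the tetrasubstituted enolate from the doubly activated C–H next to the isoxazole, or closure through oxygen, may be faster than formation of the hindered C–C bond, so that the annulation stalls after the first bond. The fallback makes the two bonds in separate, known operations and sets out from acid chloride 14 and isoxazole 8. With N,O-dimethylhydroxylamine hydrochloride and pyridine in CH2Cl2, 14 should give the Weinreb amide N-methoxy-N,5-dimethyl-2-(3-methylbut-2-en-1-yl)hex-4-enamide F1. The lateral anion of 8 (LiN(iPr)2, THF, −78 °C) is acylated by F1, whose chelated tetrahedral intermediate holds back enolisation and over-addition until work-up. This gives the keto ester ethyl 5-[2,10-dimethyl-7-(3-methylbut-2-en-1-yl)-6-oxoundeca-2,9-dien-5-yl]-3-ethyl-1,2-oxazole-4-carboxylate F2. A Dieckmann condensation under equilibrating conditions (KOtBu, tBuOH/THF, rt to 50 °C) then lets the minor enolate at the diprenylmethine carbon close onto the ester. The equilibrium is pulled over by the potassium salt of the vinylogous acid, and acidification rejoins the route at 17.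

Step 8. Slow dehydrochlorination of the hindered acyl chloride, together with amine-induced dimerisation or adventitious hydrolysis of the ketene during filtration and distillation, may leave too little monomer. The fallback generates the ketene in the flask by E1cB fragmentation of a hindered aryl ester enolate, a known way to feed ketenes to organolithiums, and sets out from 14. With lithium 2,6-di-tert-butyl-4-methylphenoxide (from the phenol and n-BuLi in THF), 14 should give the aryl ester 2,6-di-tert-butyl-4-methylphenyl 5-methyl-2-(3-methylbut-2-en-1-yl)hex-4-enoate F3. F3 is deprotonated with LiN(iPr)2 at −78 °C and combined with lithiated 8. On warming towards room temperature the ester enolate expels the aryloxide and releases the ketene slowly in the presence of its trap. The route is rejoined at 15, which is consumed as it forms under the conditions of step 9.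

Step 3. Claisen self-condensation of the lateral anion with the ester of unmetalated 6, and a second prenylation through proton exchange between product and anion, may erode the mono-alkylated ester. The fallback installs the prenyl group before the heterocycle is built and sets out from 1 and 7. The dianion of 1 (NaH, then n-BuLi, THF, 0 °C) is alkylated at its terminal carbon by 7 to give ethyl 7-methyl-3-oxooct-6-enoate F4. Pyrrolidine (toluene, Dean–Stark trap) converts F4 into the enamine ethyl (E)-7-methyl-3-(pyrrolidin-1-yl)octa-2,6-dienoate F5. Cycloaddition of F5 with nitrile oxide 4, generated from 3 with POCl3/Et3N as in step 2, gives the isoxazoline ethyl 3-ethyl-5-(4-methylpent-3-en-1-yl)-5-(pyrrolidin-1-yl)-4,5-dihydro-1,2-oxazole-4-carboxylate F6. F6 loses pyrrolidine in the flask and joins the route at 8.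

**Further compounds**
F1 | step 9 | N-methoxy-N,5-dimethyl-2-(3-methylbut-2-en-1-yl)hex-4-enamide | CON(C)C(=O)C(CC=C(C)C)CC=C(C)C
F2 | step 9 | ethyl 5-[2,10-dimethyl-7-(3-methylbut-2-en-1-yl)-6-oxoundeca-2,9-dien-5-yl]-3-ethyl-1,2-oxazole-4-carboxylate (racemic) | CCOC(=O)c1c(CC)noc1C(CC=C(C)C)C(=O)C(CC=C(C)C)CC=C(C)C
F3 | step 8 | 2,6-di-tert-butyl-4-methylphenyl 5-methyl-2-(3-methylbut-2-en-1-yl)hex-4-enoate | Cc1cc(C(C)(C)C)c(OC(=O)C(CC=C(C)C)CC=C(C)C)c(C(C)(C)C)c1
F4 | step 3 | ethyl 7-methyl-3-oxooct-6-enoate | CCOC(=O)CC(=O)CCC=C(C)C
F5 | step 3 | ethyl (E)-7-methyl-3-(pyrrolidin-1-yl)octa-2,6-dienoate | CCOC(=O)/C=C(\CCC=C(C)C)N1CCCC1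
F6 | step 3 | ethyl 3-ethyl-5-(4-methylpent-3-en-1-yl)-5-(pyrrolidin-1-yl)-4,5-dihydro-1,2-oxazole-4-carboxylate (racemic, relative configuration not defined) | CCOC(=O)C1C(CC)=NOC1(CCC=C(C)C)N1CCCC1
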